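A one-step world, first end groups plus second end groups to links, sends the links of a flask towards the charge of whichever group is short. I test that on two flasks that differ in one charge.

all flasks: first end groups 0.10 M; temperature 70 °C

| run | second end groups | remark | time |
|---|---|---|---|
| green | 0.10 M | the very flask that is asked about, followed so far |  |
| blue | 0.20 M | run made earlier |  |
| flask | 0.100 M |  | 1.0 h |

| run | time / min | links / % |
|---|---|---|
| green | 2.00 | 37.8 |
| green | 6.00 | 43.9 |
| green | 10.0 | 47.2 |
| green | 15.0 | 49.2 |
| green | 20.0 | 50.0 |
| green | 30.0 | 53.6 |
| green | 40.0 | 52.6 |
| blue | 8.00 | 56.0 |
| blue | 15.0 | 55.6 |
| blue | 25.0 | 56.1 |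
| blue | 30.0 | 54.9 |
| blue | 40.0 | 56.7 |
| blue | 50.0 | 53.8 |
| blue | 60.0 | 54.7 |

(each reading ± 1 percentage point)

- north: change nothing and wait 30 min more
- west: at 1.0 h raise the temperature by 15 K, then wait 30 min
- south-east: at 1.0 h take out 90 % of the links then present, then wait 30 min
- north-east: at 1.0 h add second end groups, 50.0 % of the amount charged, then wait 30 min

- links, in percent of the first end groups first charged, at 1.0 h
- the option that brings most further links ("none" if no option brings more than 2 percentage points) (north / west / south-east / north-east / none)
- links present, with what was taken out counted in, in percent of the first end groups first charged, after north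
- links present, with what was taken out counted in, in percent of the first end groups first charged, after west

- removed links is counted in
- the earlier runs do not show what temperature does; that part of a forecast is a guess
- additions bring no volume worth counting

Green, the flask asked about, and blue both start with 0.10 M first end groups at 70 °C, but blue has c(second end groups) = 0.20 M against 0.10 M in green. Blue's readings stay flat from 8.00 min to 60.0 min. With that excess I assume its first end groups are used up, yet the readings average 55.4 %, not 100 %. I call this reading the ceiling share, the links standing per first end group used up.

I give green the same ceiling and treat its distance below it as a small correction, the first end groups still unused. With equal charges each group's partner thins out with it, so in a one-step world a small rest falls as one over time. At 20.0 min green reads 50.0 %, which puts the rest at 9.75 %, a rough figure given the scatter. At 1.0 h I reckon a rest of 3.25 %, so 53.6 % links, which is less than blue's ceiling by 1.8 percentage points. Another 30 min gives 54.2 %. I commit to no number for west or south-east.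

The forecast gives 53 % at 1.0 h, 53.2 % after north, 53.5 % after west, and best none, on the ground that “the reaction should be dead”.

The flask gives 53.4 % at 1.0 h, 54.1 % after north and 78.1 % after west. The best option is west, with a gain of 25 points.

    first end groups + second end groups → links (k = 4.00 M⁻¹ min⁻¹, Ea = 65.0 kJ mol⁻¹)
    links ⇌ isomer of the product (K = 0.800, k = 0.200 min⁻¹, Ea = 86.0 kJ mol⁻¹, ΔH = −77.0 kJ mol⁻¹)
    (constants at 70 °C)

The flask's missing part stands as isomer of the product, 42.6 % beside 53.4 % links at 1.00 h. The main reason for the shortfall is the loss of links to isomer of the product, both ways: without it this flask stands at 96.0 % links at 1.0 h instead of 53.4 %. With the way back from isomer to links taken away, west gains −0.34 points instead of 25 points, which is a part of the story, not the whole. In this flask the share times the 96.0 % of first end groups used up gives 53.2 % links. In a neighbour flask with c(second end groups) = 0.040 M, the second end groups are the limiting reagent, with 0 % left at 1.00 h, so the share on the 40.0 % of first end groups used up gives 22.2 %. The computed run gives 22.2 %.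

Readings and results were generated by integration from invented constants, and the scatter is random.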